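**Retrosynthetic overview**
1. Cut the CH2 bridge at pyranone C-3. This bond is made by an intermolecular Michael addition of the 4-hydroxy-2-pyranone to an ortho-quinone methide of the arene half.
2. The quinone methide comes from a Mannich base, made from the prenylated acylphloroglucinol and Eschenmoser's salt at its only free ring CH.
3. The arene half comes from tris-MOM phloroglucinol by two directed lithiations. Prenyl bromide goes on first, then (S)-2-methylbutanal from the chiral pool, followed by oxidation and MOM removal.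
4. The pyranone comes from a 3,5-dioxo ester, made by the dianion aldol of methyl 3-oxopentanoate with propanal and then oxidation.
5. Ring order: ring A (benzene) is bought. Ring B (pyranone) is the only ring built, by lactonisation, before the two halves are joined.

Assumption: the stereocentre written [C@@H] decodes as S, and commercial (S)-2-methylbutan-1-ol of high ee is its source.

**Step 1**
Reactants: 1 methyl 3-oxopentanoate; 2 propanal
Product: 4 methyl 5-hydroxy-4-methyl-3-oxoheptanoate (racemic syn/anti mixture), via dianion 3 (not isolated)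
Conditions: NaH (1.1 equiv), THF, 0 °C; n-BuLi (1.05 equiv), 0 °C; 2 (1.1 equiv), −78 °C; then 1 M HCl
Reagents that add atoms: none
Why: In this Weiler dianion aldol addition the more basic γ-carbanion adds to the aldehyde faster than it enolises it, and both new stereocentres are erased in steps 2 and 3, so the mixture is carried on.

**Step 2**
Reactants: 4 methyl 5-hydroxy-4-methyl-3-oxoheptanoate
Product: 5 methyl 4-methyl-3,5-dioxoheptanoate
Conditions: Dess–Martin periodinane (1.3 equiv), CH2Cl2, 0 °C → rt
Reagents that add atoms: none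
Why: The Dess–Martin oxidation converts the secondary alcohol to the ketone under nearly neutral conditions that leave the β-keto ester untouched.

**Step 3**
Reactants: 5 methyl 4-methyl-3,5-dioxoheptanoate
Product: 6 6-ethyl-4-hydroxy-5-methyl-2H-pyran-2-one
Conditions: DBU (1.5 equiv), toluene, 60 °C; then 1 M HCl
Reagents that add atoms: none
Why: In this base-mediated lactonisation the C-5 enolate oxygen attacks the methyl ester, and the conjugated 4-hydroxy-2-pyranone formed is a strong thermodynamic sink.

**Step 4**
Reactants: 7 phloroglucinol (anhydrous)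
Product: 8 1,3,5-tris(methoxymethoxy)benzene
Conditions: MOMCl (4 equiv), i-Pr2NEt (5 equiv), DMF, 0 °C → rt
Reagents that add atoms: chloromethyl methyl ether (MOMCl), COCCl
Why: In this Williamson-type O-alkylation the hard chloromethyl ether reacts at oxygen rather than carbon, and it installs three groups that direct lithiation.

**Step 5**
Reactants: 8 1,3,5-tris(methoxymethoxy)benzene; 9 prenyl bromide
Product: 11 1,3,5-tris(methoxymethoxy)-2-(3-methylbut-2-en-1-yl)benzene, via aryllithium 10 (not isolated)
Conditions: n-BuLi (1.1 equiv), THF, 0 °C, 1 h; 9 (1.3 equiv), −78 °C → rt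
Reagents that add atoms: none
Why: Directed ortho-metalation between two OMOM groups is followed by SN2 alkylation with the primary allylic bromide, and the three ring CH positions are equivalent, so only one regioisomer can form.

**Step 6**
Reactants: 12 (S)-2-methylbutan-1-ol
Product: 13 (S)-2-methylbutanal
Conditions: TEMPO (1 mol %), KBr (10 mol %), aq NaOCl (1.1 equiv, NaHCO3 to pH 9.5), CH2Cl2/H2O, 0 °C; distil
Reagents that add atoms: none
Why: The Anelli oxidation stops at the aldehyde, and at 0 °C in the buffered two-phase medium it does not epimerise the chiral-pool α-stereocentre.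

**Step 7**
Reactants: 11 1,3,5-tris(methoxymethoxy)-2-(3-methylbut-2-en-1-yl)benzene; 13 (S)-2-methylbutanal
Product: 15 (2S)-2-methyl-1-[2,4,6-tris(methoxymethoxy)-3-(3-methylbut-2-en-1-yl)phenyl]butan-1-ol (mixture of C-1 epimers), via aryllithium 14 (not isolated)
Conditions: n-BuLi (1.1 equiv), THF, −10 → 0 °C, 1 h; 13 (1.3 equiv), −78 °C; then sat. aq NH4Cl
Reagents that add atoms: none
Why: Directed ortho-metalation at either of the two equivalent doubly flanked CH positions is followed by 1,2-addition to the aldehyde, which at −78 °C is faster than enolisation, so C-2 stays S and the unselective carbinol centre is erased in step 8.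

**Step 8**
Reactants: 15 (2S)-2-methyl-1-[2,4,6-tris(methoxymethoxy)-3-(3-methylbut-2-en-1-yl)phenyl]butan-1-ol
Product: 16 (2S)-2-methyl-1-[2,4,6-tris(methoxymethoxy)-3-(3-methylbut-2-en-1-yl)phenyl]butan-1-one
Conditions: Dess–Martin periodinane (1.3 equiv), pyridine (3 equiv), CH2Cl2, 0 °C → rt
Reagents that add atoms: none
Why: The pyridine-buffered Dess–Martin oxidation gives the aryl ketone without touching the MOM acetals, the trisubstituted alkene or the α-stereocentre.

**Step 9**
Reactants: 16 (2S)-2-methyl-1-[2,4,6-tris(methoxymethoxy)-3-(3-methylbut-2-en-1-yl)phenyl]butan-1-one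
Product: 17 (2S)-2-methyl-1-[2,4,6-trihydroxy-3-(3-methylbut-2-en-1-yl)phenyl]butan-1-one
Conditions: 3 M aq HCl (cat.), MeOH (0.02 M), 45 °C, 2–3 h, stopped at full conversion
Reagents that add atoms: none
Why: Acid-catalysed acetal exchange with a large excess of methanol removes all three MOM groups as dimethoxymethane, under conditions too mild and brief for chroman closure or for enolisation of the hydrogen-bonded ketone.

**Step 10**
Reactants: 17 (2S)-2-methyl-1-[2,4,6-trihydroxy-3-(3-methylbut-2-en-1-yl)phenyl]butan-1-one; 18 Eschenmoser's salt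
Product: 19 (2S)-1-{3-[(dimethylamino)methyl]-2,4,6-trihydroxy-5-(3-methylbut-2-en-1-yl)phenyl}-2-methylbutan-1-one hydroiodide
Conditions: 18 (1.05 equiv), MeCN, 0 °C → rt, 2 h; concentrate, triturate with Et2O
Reagents that add atoms: none
Why: This Mannich reaction uses a preformed iminium salt at the only free nucleophilic ring carbon, and with no free formaldehyde present the methylene-bis homodimer is avoided and the product is stored as its stable ammonium salt.

**Step 11**
Reactants: 19 Mannich base hydroiodide; 6 6-ethyl-4-hydroxy-5-methyl-2H-pyran-2-one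
Product: 21 6-ethyl-4-hydroxy-5-methyl-3-({2,4,6-trihydroxy-3-[(2S)-2-methylbutanoyl]-5-(3-methylbut-2-en-1-yl)phenyl}methyl)-2H-pyran-2-one, via ortho-quinone methide 20 (not isolated)
Conditions: 6 (1.5 equiv), Et3N (2.2 equiv), MeCN, 40 °C, Ar; then aq citric acid wash
Reagents that add atoms: none
Why: Base-induced E1cB loss of dimethylamine gives the quinone methide, and the pyranone enolate adds through C-3 in an intermolecular Michael addition driven by rearomatisation, while the fully substituted arene half cannot homodimerise and the phenolate-conjugated ketone is not enolised, so the S centre is kept.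

**Compound list**
1 | methyl 3-oxopentanoate | CCC(=O)CC(=O)OC | starting material
2 | propanal | CCC=O | starting material
3 | sodium lithium dianion of methyl 3-oxopentanoate | [Na+].[Li+].CC=C([O-])C=C([O-])OC | intermediate
4 | methyl 5-hydroxy-4-methyl-3-oxoheptanoate (racemic syn/anti mixture) | CCC(O)C(C)C(=O)CC(=O)OC | intermediate
5 | methyl 4-methyl-3,5-dioxoheptanoate | CCC(=O)C(C)C(=O)CC(=O)OC | intermediate
6 | 6-ethyl-4-hydroxy-5-methyl-2H-pyran-2-one | CCc1oc(=O)cc(O)c1C | intermediate
7 | phloroglucinol (benzene-1,3,5-triol) | Oc1cc(O)cc(O)c1 | starting material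
8 | 1,3,5-tris(methoxymethoxy)benzene | COCOc1cc(OCOC)cc(OCOC)c1 | intermediate
9 | prenyl bromide (1-bromo-3-methylbut-2-ene) | CC(C)=CCBr | starting material
10 | 2,4,6-tris(methoxymethoxy)phenyllithium | [Li]c1c(OCOC)cc(OCOC)cc1OCOC | intermediate
11 | 1,3,5-tris(methoxymethoxy)-2-(3-methylbut-2-en-1-yl)benzene | CC(C)=CCc1c(OCOC)cc(OCOC)cc1OCOC | intermediate
12 | (S)-2-methylbutan-1-ol | CC[C@H](C)CO | starting material
13 | (S)-2-methylbutanal | CC[C@H](C)C=O | intermediate
14 | 2,4,6-tris(methoxymethoxy)-3-(3-methylbut-2-en-1-yl)phenyllithium | [Li]c1c(OCOC)cc(OCOC)c(CC=C(C)C)c1OCOC | intermediate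
15 | (2S)-2-methyl-1-[2,4,6-tris(methoxymethoxy)-3-(3-methylbut-2-en-1-yl)phenyl]butan-1-ol (C-1 epimers) | CC[C@H](C)C(O)c1c(OCOC)cc(OCOC)c(CC=C(C)C)c1OCOC | intermediate
16 | (2S)-2-methyl-1-[2,4,6-tris(methoxymethoxy)-3-(3-methylbut-2-en-1-yl)phenyl]butan-1-one | CC[C@H](C)C(=O)c1c(OCOC)cc(OCOC)c(CC=C(C)C)c1OCOC | intermediate
17 | (2S)-2-methyl-1-[2,4,6-trihydroxy-3-(3-methylbut-2-en-1-yl)phenyl]butan-1-one | CC[C@H](C)C(=O)c1c(O)cc(O)c(CC=C(C)C)c1O | intermediate
18 | Eschenmoser's salt (N,N-dimethylmethyleneiminium iodide) | C=[N+](C)C.[I-] | starting material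
19 | (2S)-1-{3-[(dimethylamino)methyl]-2,4,6-trihydroxy-5-(3-methylbut-2-en-1-yl)phenyl}-2-methylbutan-1-one hydroiodide | CC[C@H](C)C(=O)c1c(O)c(C[NH+](C)C)c(O)c(CC=C(C)C)c1O.[I-] | intermediate
20 | 3,5-dihydroxy-6-methylidene-4-[(2S)-2-methylbutanoyl]-2-(3-methylbut-2-en-1-yl)cyclohexa-2,4-dien-1-one | C=C1C(=O)C(CC=C(C)C)=C(O)C(C(=O)[C@@H](C)CC)=C1O | intermediate
21 | 6-ethyl-4-hydroxy-5-methyl-3-({2,4,6-trihydroxy-3-[(2S)-2-methylbutanoyl]-5-(3-methylbut-2-en-1-yl)phenyl}methyl)-2H-pyran-2-one | CCc1oc(=O)c(Cc2c(O)c(CC=C(C)C)c(O)c(C(=O)[C@@H](C)CC)c2O)c(O)c1C | target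

**Step count**
Total step count: 11. Longest linear sequence: 7 (steps 4, 5, 7, 8, 9, 10, 11).

**Steps most likely to fail**

**Step 7.** n-BuLi may deprotonate the allylic-benzylic CH2 of 11 instead of the ring.
- The fallback replaces C–H deprotonation by halogen–lithium exchange. It sets out from 8 and comes back to the route at 14.
- Treat 8 with NBS (2.0 equiv, MeCN, 0 °C) to give 2,4-dibromo-1,3,5-tris(methoxymethoxy)benzene F1.
- Exchange one bromine with n-BuLi (1.0 equiv, THF, −78 °C) to give 3-bromo-2,4,6-tris(methoxymethoxy)phenyllithium F2.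
- Alkylate F2 with 9 to give 2-bromo-1,3,5-tris(methoxymethoxy)-4-(3-methylbut-2-en-1-yl)benzene F3.
- Exchange the remaining bromine with n-BuLi at −78 °C. This is much faster than any C–H deprotonation and delivers aryllithium 14, which is then treated with 13 as before.

**Step 9.** Acid may close the prenyl group onto a neighbouring phenol to give a chroman, or the released formaldehyde equivalent may bridge two molecules of 17.
- The fallback drops the protecting groups altogether. It sets out from 13, with 7 and 9 as partners, and comes back at 17.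
- Pinnick oxidation of 13 (NaClO2, NaH2PO4, 2-methylbut-2-ene, t-BuOH/H2O) gives (S)-2-methylbutanoic acid F4.
- (COCl)2 with catalytic DMF in CH2Cl2 gives (S)-2-methylbutanoyl chloride F5.
- Friedel–Crafts acylation of 7 (AlCl3, CH2Cl2/PhNO2, 0 → 40 °C) gives (2S)-2-methyl-1-(2,4,6-trihydroxyphenyl)butan-1-one F6.
- Direct C-prenylation of the phenolate of F6 with 9 (aq KOH, 0 °C) gives 17 after removal of the diprenylated material. The ee is checked by chiral HPLC.

**Step 11.** The quinone methide may be trapped poorly, or the bridge may scramble to give homodimers.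
- The fallback reverses the roles of donor and acceptor. It sets out from 6, with 18 and 17 as partners, and comes back at 21.
- Compound 6 and 18 in CH2Cl2 at 0 °C give 3-[(dimethylamino)methyl]-6-ethyl-4-hydroxy-5-methyl-2H-pyran-2-one hydroiodide F7.
- F7 is added slowly to a solution of 17 (2 equiv) and Et3N in CHCl3 at rt.
- The transient 6-ethyl-5-methyl-3-methylidene-2H-pyran-2,4(3H)-dione F8 therefore always meets an excess of the phloroglucinol, which adds through its free ring carbon in a Michael addition to give 21.

**Further compounds**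
F1 | step 7 | 2,4-dibromo-1,3,5-tris(methoxymethoxy)benzene | COCOc1cc(OCOC)c(Br)c(OCOC)c1Br
F2 | step 7 | 3-bromo-2,4,6-tris(methoxymethoxy)phenyllithium | [Li]c1c(OCOC)cc(OCOC)c(Br)c1OCOC
F3 | step 7 | 2-bromo-1,3,5-tris(methoxymethoxy)-4-(3-methylbut-2-en-1-yl)benzene | CC(C)=CCc1c(OCOC)cc(OCOC)c(Br)c1OCOC
F4 | step 9 | (S)-2-methylbutanoic acid | CC[C@H](C)C(=O)O
F5 | step 9 | (S)-2-methylbutanoyl chloride | CC[C@H](C)C(=O)Cl
F6 | step 9 | (2S)-2-methyl-1-(2,4,6-trihydroxyphenyl)butan-1-one | CC[C@H](C)C(=O)c1c(O)cc(O)cc1O
F7 | step 11 | 3-[(dimethylamino)methyl]-6-ethyl-4-hydroxy-5-methyl-2H-pyran-2-one hydroiodide | CCc1oc(=O)c(C[NH+](C)C)c(O)c1C.[I-]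
F8 | step 11 | 6-ethyl-5-methyl-3-methylidene-2H-pyran-2,4(3H)-dione | CCC1=C(C)C(=O)C(=C)C(=O)O1
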